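**Plan**

- The target is a tridepside without stereocentres. Retrosynthesis removes two benzyl groups, then cuts the ring A acyl–B4 oxygen ester, then ring B itself at B1–B6, and last the acyl–oxygen bond between the opened chain and the C4 oxygen of ring C.
- Ring B (the middle ring: ester carbon on B1, hydroxyl on B2, acylated oxygen on B4, methyl on B6) has the orsellinate pattern of a folded tetraketide. Unfolded it is a 3,5,7-trioxooctanoyl chain on the ring C phenol, with chain C2 and C7 becoming B1 and B6.
- Forward: the dioxinone is acetylated twice and its acylketene is captured by benzyl orsellinate (ring C). Aldol–aromatisation of the triketo aryl ester then closes ring B.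
- The ring A acid comes from 2,3-dimethoxytoluene by C–H borylation/oxidation, benzylation, formylation and oxidation. It is esterified onto the B4 hydroxyl, and hydrogenolysis finishes the route.
- No stereochemistry has to be set; the two transient centres of the aldol adduct vanish on aromatisation.

Key step: step 9

Assumption: the hydrogen-bonded 2-hydroxyl of the ring C benzyl ester is carried unprotected, since chelation to the ortho ester carbonyl should keep it out of both the ketene capture and the later acylation.

**Route**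

Step 1
Reactants: 1 2,3-dimethoxytoluene
Product: 3 3,4-dimethoxy-5-methylphenol, via aryl pinacol boronate 2 (not isolated)
Conditions: [Ir(OMe)(cod)]2 (1.5 mol%; cod = 1,5-cyclooctadiene), 4,4'-di-tert-butyl-2,2'-bipyridine (3 mol%), B2pin2 (0.55 equiv), THF, 80 °C; evaporate; then KHSO5 (as 2KHSO5·KHSO4·K2SO4), acetone/H2O, rt
Reagents that add atoms: potassium peroxymonosulfate, [K+].[O-]S(=O)(=O)OO
Why: Iridium-catalysed aromatic C–H borylation is sterically controlled and should take only the C–H of 1 that has no ortho substituent (C5, meta to the methyl group), after which peroxide oxidation of the C–B bond of 2 should deliver the phenol in the same flask.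

Step 2
Reactants: 3 3,4-dimethoxy-5-methylphenol
Product: 4 5-(benzyloxy)-1,2-dimethoxy-3-methylbenzene
Conditions: BnBr, K2CO3, DMF, rt
Reagents that add atoms: benzyl bromide, BrCc1ccccc1
Why: Williamson etherification of the phenoxide with benzyl bromide should be clean and installs a group that later leaves together with the ring C benzyl ester.

Step 3
Reactants: 4 5-(benzyloxy)-1,2-dimethoxy-3-methylbenzene
Product: 6 2-(benzyloxy)-4,5-dimethoxy-6-methylbenzaldehyde, via aryl iminium chloride 5 (not isolated)
Conditions: POCl3, DMF, 0 → 70 °C; then ice-water, rt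
Reagents that add atoms: N,N-dimethylformamide, CN(C)C=O (formyl carbon); water, O (carbonyl oxygen)
Why: Vilsmeier–Haack formylation should occur at C4 of 4, ortho to the benzyloxy group and para to the unhindered 1-methoxy group, rather than at C6 between two alkoxy groups, in line with the behaviour of orcinol dialkyl ethers; water then hydrolyses the iminium salt 5.

Step 4
Reactants: 6 2-(benzyloxy)-4,5-dimethoxy-6-methylbenzaldehyde
Product: 7 2-(benzyloxy)-4,5-dimethoxy-6-methylbenzoic acid
Conditions: NaClO2, NaH2PO4, 2-methyl-2-butene, t-BuOH/H2O, rt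
Reagents that add atoms: sodium chlorite, [Na+].[O-]Cl=O
Why: Pinnick oxidation should convert the hindered, electron-rich aldehyde into the acid under buffered conditions, 2-methyl-2-butene removing the hypochlorous acid that would otherwise chlorinate the ring.

Step 5
Reactants: 8 2,2,6-trimethyl-4H-1,3-dioxin-4-one
Product: 10 2,2-dimethyl-6-(2-oxopropyl)-4H-1,3-dioxin-4-one, via lithium dienolate 9 (not isolated)
Conditions: LiN(SiMe3)2 (1.0 equiv), THF, −78 °C; then AcCl (0.5 equiv), −78 °C; 1 M HCl quench
Reagents that add atoms: acetyl chloride, CC(=O)Cl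
Why: Deprotonation of the 6-methyl group gives the vinylogous ester dienolate 9, which is C-acylated at its terminal carbon by acetyl chloride (Claisen-type acylation); two equivalents of enolate are used per acid chloride because the product is the stronger acid.

Step 6
Reactants: 10 2,2-dimethyl-6-(2-oxopropyl)-4H-1,3-dioxin-4-one
Product: 12 6-(2,4-dioxopentyl)-2,2-dimethyl-4H-1,3-dioxin-4-one, via dilithium dianion 11 (not isolated)
Conditions: LiN(iPr)2 (commercial solution, 2.2 equiv), THF, −78 → −40 °C; then MeC(O)N(OMe)Me, −78 → 0 °C; 1 M HCl quench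
Reagents that add atoms: N-methoxy-N-methylacetamide, CON(C)C(C)=O
Why: A second deprotonation at the terminal methyl ketone gives dianion 11, which, as in the acylation of β-dicarbonyl dianions, should react at its more basic terminal carbon with the Weinreb amide, whose chelated tetrahedral adduct prevents a second addition.

Step 7
Reactants: 13 orsellinic acid (2,4-dihydroxy-6-methylbenzoic acid)
Product: 14 benzyl 2,4-dihydroxy-6-methylbenzoate (benzyl orsellinate)
Conditions: BnBr, KHCO3, DMF, rt
Reagents that add atoms: benzyl bromide, BrCc1ccccc1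
Why: Bicarbonate ionises only the carboxylic acid, so SN2 alkylation of the carboxylate should give the benzyl ester with both phenols untouched and without heating the decarboxylation-prone acid.

Step 8
Reactants: 12 6-(2,4-dioxopentyl)-2,2-dimethyl-4H-1,3-dioxin-4-one; 14 benzyl 2,4-dihydroxy-6-methylbenzoate
Product: 16 benzyl 2-hydroxy-6-methyl-4-[(3,5,7-trioxooctanoyl)oxy]benzoate, via acylketene 15 (not isolated)
Conditions: toluene, 110 °C, 12 added slowly to 14 (1.3 equiv); concentrate, crude 16 used directly
Reagents that add atoms: none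
Why: Retro-[4+2] fragmentation of the dioxinone releases acetone and acylketene 15, to which the free 4-hydroxyl of 14 should add (ketene acylation of a phenol) while the chelated, flanked 2-hydroxyl stays out; the ring B–ring C ester is thus made under neutral conditions before ring B exists.

Step 9
Reactants: 16 benzyl 2-hydroxy-6-methyl-4-[(3,5,7-trioxooctanoyl)oxy]benzoate
Product: 18 benzyl 4-[(2,4-dihydroxy-6-methylbenzoyl)oxy]-2-hydroxy-6-methylbenzoate, via aldol adduct 17 (not isolated)
Conditions: Cs2CO3 (2.2 equiv), dry THF, 0 °C → rt; then HCl (4 M in 1,4-dioxane), rt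
Reagents that add atoms: none
Why: Cs2CO3 removes a proton from chain C2, the CH2 between the aryl ester and the C3 ketone, and the enolate adds to the C7 methyl ketone to give the cyclic aldol 17; acid then eliminates water and the C3 and C5 carbonyls enolise, so that the C2–C7 bond becomes B1–B6 of an aromatic ring with the ester on B1, hydroxyls on B2 and B4 and the methyl group on B6. The closest known reaction type is the aldol cyclo-aromatisation of 3,5,7-triketo esters to resorcylates (biomimetic polyketide folding). Ring B closes in a 6-(enolendo)-exo-trig mode. The two stereocentres of 17 form as a mixture and are erased on aromatisation, so no stereocontrol is needed. The step needs C2-on-C7 aldol closure to win over attack of C6 or of the C5 enol oxygen on the ester carbonyl (Claisen closure or pyranone formation, both expelling the ring C aryloxide): the ketone is the better electrophile for the stabilised C2 enolate, the large caesium ion avoids the tight chelation that favours Claisen closure, and in the alcohol-free medium an aryloxide lost by E1cB can only add back to the ketene. The chelated ring C 2-hydroxyl, once deprotonated, should also make that aryloxide a poorer leaving group, and the acid stage makes the aldol irreversible through aromatisation.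

Step 10
Reactants: 7 2-(benzyloxy)-4,5-dimethoxy-6-methylbenzoic acid; 18 benzyl 4-[(2,4-dihydroxy-6-methylbenzoyl)oxy]-2-hydroxy-6-methylbenzoate
Product: 20 benzyl 4-{[4-{[2-(benzyloxy)-4,5-dimethoxy-6-methylbenzoyl]oxy}-2-hydroxy-6-methylbenzoyl]oxy}-2-hydroxy-6-methylbenzoate, via mixed anhydride 19 (not isolated)
Conditions: (CF3CO)2O, toluene, rt; aq NaHCO3 work-up
Reagents that add atoms: none
Why: Trifluoroacetic anhydride turns the electron-rich 2,6-disubstituted acid into mixed anhydride 19, which has acylium character and should acylate the only non-chelated phenol of 18, the B4 hydroxyl (mixed-anhydride depside esterification), the B2 and C2 hydroxyls being held in hydrogen bonds to their ortho ester carbonyls.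

Step 11
Reactants: 20 benzyl 4-{[4-{[2-(benzyloxy)-4,5-dimethoxy-6-methylbenzoyl]oxy}-2-hydroxy-6-methylbenzoyl]oxy}-2-hydroxy-6-methylbenzoate
Product: 21 2-hydroxy-4-{[2-hydroxy-4-{[2-hydroxy-4,5-dimethoxy-6-methylbenzoyl]oxy}-6-methylbenzoyl]oxy}-6-methylbenzoic acid (CNP0139469.0)
Conditions: H2 (1 atm), 10% Pd/C, EtOAc, rt
Reagents that add atoms: none
Why: Catalytic hydrogenolysis should cleave the benzyl ester and the benzyl aryl ether while both depside esters and the methyl ethers are inert, and room temperature avoids decarboxylation of the freed acid.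

**Compound list**

1 | 2,3-dimethoxytoluene | COc1cccc(C)c1OC | starting material
2 | 2-(3,4-dimethoxy-5-methylphenyl)-4,4,5,5-tetramethyl-1,3,2-dioxaborolane | COc1cc(B2OC(C)(C)C(C)(C)O2)cc(C)c1OC | intermediate (not isolated)
3 | 3,4-dimethoxy-5-methylphenol | COc1cc(O)cc(C)c1OC | intermediate
4 | 5-(benzyloxy)-1,2-dimethoxy-3-methylbenzene | COc1cc(OCc2ccccc2)cc(C)c1OC | intermediate
5 | N-{[2-(benzyloxy)-4,5-dimethoxy-6-methylphenyl]methylidene}-N-methylmethanaminium chloride | C[N+](C)=Cc1c(C)c(OC)c(OC)cc1OCc1ccccc1.[Cl-] | intermediate (not isolated)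
6 | 2-(benzyloxy)-4,5-dimethoxy-6-methylbenzaldehyde | COc1cc(OCc2ccccc2)c(C=O)c(C)c1OC | intermediate
7 | 2-(benzyloxy)-4,5-dimethoxy-6-methylbenzoic acid | COc1cc(OCc2ccccc2)c(C(=O)O)c(C)c1OC | intermediate
8 | 2,2,6-trimethyl-4H-1,3-dioxin-4-one | CC1=CC(=O)OC(C)(C)O1 | starting material
9 | lithium 2,2-dimethyl-6-methylidene-6H-1,3-dioxin-4-olate | [Li+].C=C1C=C([O-])OC(C)(C)O1 | intermediate (not isolated)
10 | 2,2-dimethyl-6-(2-oxopropyl)-4H-1,3-dioxin-4-one | CC(=O)CC1=CC(=O)OC(C)(C)O1 | intermediate
11 | dilithium 2,2-dimethyl-6-(2-oxidoprop-2-en-1-ylidene)-6H-1,3-dioxin-4-olate | [Li+].[Li+].C=C([O-])C=C1C=C([O-])OC(C)(C)O1 | intermediate (not isolated)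
12 | 6-(2,4-dioxopentyl)-2,2-dimethyl-4H-1,3-dioxin-4-one | CC(=O)CC(=O)CC1=CC(=O)OC(C)(C)O1 | intermediate
13 | orsellinic acid (2,4-dihydroxy-6-methylbenzoic acid) | Cc1cc(O)cc(O)c1C(=O)O | starting material
14 | benzyl 2,4-dihydroxy-6-methylbenzoate | Cc1cc(O)cc(O)c1C(=O)OCc1ccccc1 | intermediate
15 | oct-1-ene-1,3,5,7-tetrone (3,5-dioxohexanoylketene) | CC(=O)CC(=O)CC(=O)C=C=O | intermediate (not isolated)
16 | benzyl 2-hydroxy-6-methyl-4-[(3,5,7-trioxooctanoyl)oxy]benzoate | CC(=O)CC(=O)CC(=O)CC(=O)Oc1cc(C)c(C(=O)OCc2ccccc2)c(O)c1 | intermediate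
17 | benzyl 2-hydroxy-4-[(2-hydroxy-2-methyl-4,6-dioxocyclohexane-1-carbonyl)oxy]-6-methylbenzoate (racemic mixture of diastereomers, configuration not defined) | CC1(O)CC(=O)CC(=O)C1C(=O)Oc1cc(C)c(C(=O)OCc2ccccc2)c(O)c1 | intermediate (not isolated)
18 | benzyl 4-[(2,4-dihydroxy-6-methylbenzoyl)oxy]-2-hydroxy-6-methylbenzoate | Cc1cc(O)cc(O)c1C(=O)Oc1cc(C)c(C(=O)OCc2ccccc2)c(O)c1 | intermediate
19 | 2-(benzyloxy)-4,5-dimethoxy-6-methylbenzoic trifluoroacetic anhydride | COc1cc(OCc2ccccc2)c(C(=O)OC(=O)C(F)(F)F)c(C)c1OC | intermediate (not isolated)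
20 | benzyl 4-{[4-{[2-(benzyloxy)-4,5-dimethoxy-6-methylbenzoyl]oxy}-2-hydroxy-6-methylbenzoyl]oxy}-2-hydroxy-6-methylbenzoate | COc1cc(OCc2ccccc2)c(C(=O)Oc2cc(C)c(C(=O)Oc3cc(C)c(C(=O)OCc4ccccc4)c(O)c3)c(O)c2)c(C)c1OC | intermediate
21 | 2-hydroxy-4-{[2-hydroxy-4-{[2-hydroxy-4,5-dimethoxy-6-methylbenzoyl]oxy}-6-methylbenzoyl]oxy}-6-methylbenzoic acid | COc1cc(O)c(C(=O)Oc2cc(C)c(C(=O)Oc3cc(C)c(C(=O)O)c(O)c3)c(O)c2)c(C)c1OC | target

**Step count**

Total: 11 steps. Longest linear sequence: 6 steps (steps 1, 2, 3, 4, 10, 11, or steps 5, 6, 8, 9, 10, 11).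

**Steps most likely to fail**

1. Step 9. Loss of the ring C aryloxide, by Claisen closure, pyranone formation or E1cB fragmentation, may outrun the aldol closure. The fallback gives up the chain folding and takes ring B from orsellinic acid 13. Allyl bromide and K2CO3 in DMF should give allyl 4-(allyloxy)-2-hydroxy-6-methylbenzoate F1, the chelated 2-hydroxyl staying free. KOH in aqueous DMSO should hydrolyse the ester to 4-(allyloxy)-2-hydroxy-6-methylbenzoic acid F2. Esterification of F2 with 14 by N,N'-dicyclohexylcarbodiimide in toluene should give benzyl 4-{[4-(allyloxy)-2-hydroxy-6-methylbenzoyl]oxy}-2-hydroxy-6-methylbenzoate F3. Deallylation with Pd(PPh3)4 (zerovalent palladium) and morpholine then returns to the route at 18.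

2. Step 8. The acylketene may close onto its own C5 enol oxygen, or the aryl ester may not survive 110 °C, before the weakly nucleophilic phenol has been acylated. The fallback separates the thermal ketene generation from the ester-forming event. Heating 12 with 2-methylpropane-2-thiol in toluene should give S-tert-butyl 3,5,7-trioxooctanethioate F4. Thiophilic activation of F4 with AgO2CCF3 in THF at room temperature in the presence of 14 should transfer the acyl group to the phenol and return to the route at 16.

3. Step 6. Proton transfer from the enolisable Weinreb amide to the dianion, or reaction at oxygen or at the internal carbon, may erode the second acetylation. The fallback sets out from 8 and replaces dianion chemistry by soft enolisation. Enolate 9 is acylated with allyl 3-chloro-3-oxopropanoate to give allyl 4-(2,2-dimethyl-4-oxo-4H-1,3-dioxin-6-yl)-3-oxobutanoate F5. C-acetylation with MgCl2, pyridine and acetyl chloride in CH2Cl2 should give allyl 2-acetyl-4-(2,2-dimethyl-4-oxo-4H-1,3-dioxin-6-yl)-3-oxobutanoate F6. Deallylative decarboxylation with Pd(PPh3)4 and morpholine returns to the route at 12.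

**Further compounds**

F1 | step 9 | allyl 4-(allyloxy)-2-hydroxy-6-methylbenzoate | C=CCOC(=O)c1c(C)cc(OCC=C)cc1O
F2 | step 9 | 4-(allyloxy)-2-hydroxy-6-methylbenzoic acid | Cc1cc(OCC=C)cc(O)c1C(=O)O
F3 | step 9 | benzyl 4-{[4-(allyloxy)-2-hydroxy-6-methylbenzoyl]oxy}-2-hydroxy-6-methylbenzoate | C=CCOc1cc(C)c(C(=O)Oc2cc(C)c(C(=O)OCc3ccccc3)c(O)c2)c(O)c1
F4 | step 8 | S-tert-butyl 3,5,7-trioxooctanethioate | CC(=O)CC(=O)CC(=O)CC(=O)SC(C)(C)C
F5 | step 6 | allyl 4-(2,2-dimethyl-4-oxo-4H-1,3-dioxin-6-yl)-3-oxobutanoate | C=CCOC(=O)CC(=O)CC1=CC(=O)OC(C)(C)O1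
F6 | step 6 | allyl 2-acetyl-4-(2,2-dimethyl-4-oxo-4H-1,3-dioxin-6-yl)-3-oxobutanoate | C=CCOC(=O)C(C(C)=O)C(=O)CC1=CC(=O)OC(C)(C)O1
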